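**Retrosynthetic overview**
1. The target comes from a tris-TBS macrolide by HF·pyridine. The only ring, the 22-membered lactone, is built last: first the C1–O21 ester bond (Yamaguchi), then ring closure at C15–C16 by intramolecular B-alkyl Suzuki coupling, which keeps the E-C14=C15 alkene.
2. The C1–C15 iodo acid comes from an L-proline anti cross-aldol (C2–C3), an enamine Michael addition of propanal to a vinyl ketone (C4–C5), an OH-directed anti reduction (C7), and two catalytic Mukaiyama aldols (C8–C9, C10–C11) on (E)-5-iodo-4-methylpent-4-enal.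
3. The C16–C30 alcohol comes from two TRIP-catalysed allylborations (C18–C19, C20–C21), the key new IDPi-catalysed anti aldolisation of a propanal enol silane onto an enal (C22–C23), and a vinylogous Mukaiyama aldol on butanal (C26–C27, E-C24=C25).
4. All building blocks are achiral. C11 and C27 are the first stereocentres of the two fragments, and both are set by asymmetric catalysis.
5. Atom labels: C1 is the lactone C=O, C21 is the carbon bearing the lactone O, and C22–C30 is the side chain. Required configuration: 2S,3S,4R,7S,9R,11S,14E,19R,21S,22R,23R,24E,27R.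

Assumption: the four simple enol silanes and allyl-Bpin used below are treated as catalogue reagents (each enol silane is otherwise one routine O-silylation of the parent carbonyl compound).

**C1–C15 acid**

Step 1
Reactants: 1 pent-4-yn-1-ol
Product: 3 (E)-5-iodo-4-methylpent-4-en-1-ol, via alkenylalane 2 (not isolated)
Conditions: Me3Al (3 equiv), Cp2ZrCl2 (25 mol %), CH2Cl2, 0 °C to rt; then I2, THF, −30 °C; aq K2CO3
Reagents that add atoms: trimethylaluminium C[Al](C)C; iodine II
Why: Negishi Zr-catalysed carboalumination adds Me and Al syn across the terminal alkyne (Me to the internal carbon), and iodinolysis proceeds with retention, fixing the E-C14=C15 geometry.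

Step 2
Reactants: 3 (E)-5-iodo-4-methylpent-4-en-1-ol
Product: 4 (E)-5-iodo-4-methylpent-4-enal
Conditions: TEMPO (10 mol %), PhI(OAc)2 (1.1 equiv), CH2Cl2, rt
Reagents that add atoms: none
Why: The TEMPO/oxoammonium oxidation of a primary alcohol stops at the aldehyde and does not touch the vinyl iodide.

Step 3
Reactants: 4 (E)-5-iodo-4-methylpent-4-enal; 5 triethyl(vinyloxy)silane
Product: 6 (3S,6E)-7-iodo-6-methyl-3-(triethylsilyloxy)hept-6-enal (C9–C15)
Conditions: chiral IDPi (1 mol %, enantiomer giving 3S), toluene/pentane, −78 to −60 °C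
Reagents that add atoms: none
Why: In this silylium counter-anion-directed Mukaiyama aldol (single aldolisation of an acetaldehyde enol silane on a linear aliphatic aldehyde), the confined chiral anion leaves only the Re face of O-silylated 4 open, sets C11 (S), transfers TES to the aldolate and rejects the bulkier product aldehyde, so no oligomer forms.

Step 4
Reactants: 6 C9–C15 aldehyde; 7 2-(triethylsilyloxy)buta-1,3-diene
Product: 8 (5S,7S,10E)-11-iodo-10-methyl-5,7-bis(triethylsilyloxy)undeca-1,10-dien-3-one (C5–C15 vinyl ketone)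
Conditions: N-tosyltryptophan-derived B-aryl oxazaborolidinone (25 mol %, enantiomer giving Re-face attack), EtCN, −78 °C; pH 7 buffer work-up
Reagents that add atoms: none
Why: In this chiral oxazaborolidinone-catalysed Mukaiyama aldol of a ketone enol silane with an aliphatic aldehyde, the indole shields one face of the boron-bound aldehyde, so catalyst-controlled attack by the CH2 terminus of 7 gives the 9,11-syn isomer against the weak 1,3-anti bias of a β-silyloxy aldehyde, and the silyl group ends on O9.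

Step 5
Reactants: 8 C5–C15 vinyl ketone; 9 propanal
Product: 10 (2R,7S,9S,12E)-13-iodo-2,12-dimethyl-5-oxo-7,9-bis(triethylsilyloxy)tridec-12-enal
Conditions: (S)-diphenylprolinol methyl ether (10 mol %), ethyl 3,4-dihydroxybenzoate (20 mol %), propanal (3 equiv), CHCl3, 4 °C
Reagents that add atoms: none
Why: In this enamine-catalysed Michael addition of an aldehyde to a vinyl ketone, the E-enamine of propanal is shielded by the CPh2OMe group, the catechol activates the enone by hydrogen bonding, and bond formation on the open face sets C4 (R).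

Step 6
Reactants: 10 keto aldehyde; 9 propanal
Product: 11 (2S,3S,4R,9S,11S,14E)-3-hydroxy-15-iodo-2,4,14-trimethyl-7-oxo-9,11-bis(triethylsilyloxy)pentadec-14-enal
Conditions: L-proline (20 mol %), DMF, 4 °C, propanal (3 equiv) by syringe pump over 24 h
Reagents that add atoms: none
Why: In this proline-catalysed direct cross-aldol of aldehydes (hydrogen-bonded chair transition state), the propanal enamine attacks the Re face of the α-branched acceptor to give the 2,3-anti (2S,3S) aldol, which is also the Felkin (3,4-syn) matched case.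

Step 7
Reactants: 11 β-hydroxy aldehyde
Product: 12 (2S,3S,4R,9S,11S,14E)-3-(tert-butyldimethylsilyloxy)-15-iodo-2,4,14-trimethyl-7-oxo-9,11-bis(triethylsilyloxy)pentadec-14-enal
Conditions: TBSOTf (1.3 equiv), 2,6-lutidine, CH2Cl2, −78 °C
Reagents that add atoms: tert-butyldimethylsilyl triflate CC(C)(C)[Si](C)(C)OS(=O)(=O)C(F)(F)F
Why: Silyl triflate silylation caps the hindered C3 hydroxyl at low temperature before retro-aldol or C2 epimerisation can occur, and lutidine is too weak a base to enolise the ketone.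

Step 8
Reactants: 12 silylated aldehyde
Product: 13 (2S,3S,4R,9S,11S,14E)-3-(tert-butyldimethylsilyloxy)-15-iodo-2,4,14-trimethyl-7-oxo-9,11-bis(triethylsilyloxy)pentadec-14-enoic acid
Conditions: NaClO2, NaH2PO4, 2-methylbut-2-ene, t-BuOH/H2O, 0 °C
Reagents that add atoms: sodium chlorite [Na+].[O-]Cl=O
Why: Pinnick oxidation converts the α-chiral aldehyde to the acid without epimerisation and tolerates the ketone, silyl ethers and vinyl iodide.

Step 9
Reactants: 13 keto acid
Product: 15 (2S,3S,4R,7S,9R,11S,14E)-3-(tert-butyldimethylsilyloxy)-7,9,11-trihydroxy-15-iodo-2,4,14-trimethylpentadec-14-enoic acid, via dihydroxy keto acid 14 (not isolated)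
Conditions: AcOH/THF/H2O (3:1:1), rt; concentrate with toluene; then Me4NBH(OAc)3 (8 equiv), MeCN/AcOH (1:1), −30 °C
Reagents that add atoms: none
Why: The two unhindered TES ethers hydrolyse much faster than the flanked C3 TBS ether, after which the Evans–Saksena reduction binds boron to the C9 hydroxyl and delivers hydride intramolecularly through a chair to give the 7,9-anti carbinol (7S).

Step 10
Reactants: 15 triol acid
Product: 17 (2S,3S,4R,7S,9R,11S,14E)-7,9,11-triacetoxy-3-(tert-butyldimethylsilyloxy)-15-iodo-2,4,14-trimethylpentadec-14-enoic acid, via mixed anhydride 16 (not isolated)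
Conditions: Ac2O (6 equiv), pyridine, DMAP (10 mol %), CH2Cl2, 0 °C to rt; then THF/aq NaHCO3, rt
Reagents that add atoms: acetic anhydride CC(=O)OC(C)=O
Why: DMAP-catalysed acetylation esterifies the three free secondary hydroxyls (C3 is masked), and the acetic–carboxylic mixed anhydride is hydrolysed selectively in the aqueous stir.

**C16–C30 alcohol**

Step 11
Reactants: 18 butanal; 19 (E)-tert-butyldimethyl(3-methylbuta-1,3-dienyloxy)silane
Product: 20 (2E,5R)-5-hydroxy-3-methyloct-2-enal (C23–C30)
Conditions: N-tosyltryptophan-derived B-phenyl oxazaborolidinone (30 mol %, enantiomer giving Si-face attack), i-PrOH (1.2 equiv), EtCN, −78 °C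
Reagents that add atoms: none
Why: In this oxazaborolidinone-catalysed vinylogous Mukaiyama aldol of an aldehyde-derived dienol silane, γ-attack from the s-trans diene gives the E-trisubstituted enal, the catalyst-shielded aldehyde face sets C27 (R) as the first stereocentre of this fragment, and i-PrOH takes up the silyl group.

Step 12
Reactants: 20 hydroxy enal
Product: 21 (4R,6E)-6-methyl-8-oxooct-6-en-4-yl acetate
Conditions: Ac2O, pyridine, DMAP (5 mol %), CH2Cl2, 0 °C
Reagents that add atoms: acetic anhydride CC(=O)OC(C)=O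
Why: Plain acylation installs the final C27 acetate early, so this oxygen needs no further handling.

Step 13
Reactants: 21 acetoxy enal; 22 (Z)-tert-butyldimethyl(prop-1-enyloxy)silane
Product: 23 (4R,6E,8R,9R)-8-(tert-butyldimethylsilyloxy)-6,9-dimethyl-10-oxodec-6-en-4-yl acetate (C21–C30 aldehyde)
Conditions: anti-selective chiral IDPi (2–3 mol %, enantiomer giving Si-face attack), 22 (1.5 equiv), toluene, −78 to −60 °C
Reagents that add atoms: none
Why: Proposed new method: an anti- and enantioselective silylium counter-anion-directed Mukaiyama aldolisation of a propanal enol silane with an aliphatic β,β-disubstituted enal. The IDPi is silylated by 22; the TBS+/IDPi− pair O-silylates 21 to a flat 1-silyloxyallyl cation that occupies the confined anion much like the aryl oxocarbenium ions of the known reaction; 1,4-attack is blocked by the fully substituted C25; the Z-enol silane adds through an open antiperiplanar transition state to the Si face of C23 to give the 22,23-anti product and forms the C22–C23 bond; TBS transfer regenerates the silylium pair; the bulky α-branched product is excluded from the pocket, so no second aldol occurs; and the remote C27 acetate exerts no control, so selectivity is catalyst-derived. The closest known reaction type is the IDPi-catalysed syn- or anti-selective Mukaiyama aldolisation of propionaldehyde enol silanes with aromatic aldehydes.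

Step 14
Reactants: 23 C21–C30 aldehyde; 24 allylboronic acid pinacol ester
Product: 26 (4R,6E,8R,9S,10S)-8-(tert-butyldimethylsilyloxy)-10-hydroxy-6,9-dimethyltrideca-6,12-dien-4-yl acetate, via borate ester 25 (not isolated)
Conditions: (S)-TRIP phosphoric acid (10 mol %), 24 (1.5 equiv), 4 Å MS, toluene, −30 °C; aqueous work-up
Reagents that add atoms: none
Why: In this chiral phosphoric acid-catalysed allylboration (closed chair, acid bound to a boronate oxygen and the formyl H), the substrate bias in this transition state is small, so the (S)-catalyst directs Si-face attack and gives the anti-Felkin 21,22-anti/21,23-syn alcohol (21S), completing the anti,anti triad.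

Step 15
Reactants: 26 homoallylic alcohol
Product: 28 (4R,6E,8R,9S,10S)-8-(tert-butyldimethylsilyloxy)-10-hydroxy-6,9-dimethyl-12-oxododec-6-en-4-yl acetate, via vicinal diol 27 (not isolated)
Conditions: OsO4 (2 mol %), NaIO4 (3 equiv), 2,6-lutidine (2 equiv), dioxane/H2O (3:1), 0 °C, stopped at full consumption of 26
Reagents that add atoms: osmium tetroxide (catalytic O carrier) O=[Os](=O)(=O)=O; sodium periodate (terminal O source) [Na+].[O-]I(=O)(=O)=O
Why: Lemieux–Johnson cleavage takes the unhindered monosubstituted alkene in preference to the trisubstituted C24=C25 alkene, which is crowded and inductively deactivated by the allylic OTBS group.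

Step 16
Reactants: 28 β-hydroxy aldehyde (used crude); 24 allylboronic acid pinacol ester
Product: 30 (4R,6E,8R,9S,10S,12R)-8-(tert-butyldimethylsilyloxy)-10,12-dihydroxy-6,9-dimethylpentadeca-6,14-dien-4-yl acetate, via borate ester 29 (not isolated)
Conditions: (R)-TRIP phosphoric acid (10 mol %), 24 (2 equiv), 4 Å MS, toluene, −30 °C; aqueous work-up
Reagents that add atoms: none
Why: The same phosphoric acid-catalysed allylboration on an α-unbranched aldehyde is fully catalyst-controlled, and the (R)-acid directs Re-face attack to give 19R (19,21-anti) while installing the C16–C18 allyl handle.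

Step 17
Reactants: 30 anti-1,3-diol
Product: 31 (4R,6E,8R,9S,10S,12R)-8,12-bis(tert-butyldimethylsilyloxy)-10-hydroxy-6,9-dimethylpentadeca-6,14-dien-4-yl acetate (C16–C30 alcohol)
Conditions: TBSCl (1.1 equiv), imidazole, CH2Cl2/DMF, 0 °C
Reagents that add atoms: tert-butyldimethylsilyl chloride CC(C)(C)[Si](C)(C)Cl
Why: Sterically controlled monosilylation picks the C19 hydroxyl (CH2 on both sides) over the C21 hydroxyl, which is next to the C22 methine and the bulky C23 OTBS group, and leaves exactly the acylation site free.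

**Union and endgame**

Step 18
Reactants: 17 C1–C15 acid; 31 C16–C30 alcohol
Product: 33 seco-ester (acyl group of 17 on O21 of 31; 2S,3S,4R,7S,9R,11S,14E,19R,21S,22S,23R,24E,27R where 22S is a CIP change only), via Yamaguchi anhydride 32 (not isolated)
Conditions: 2,4,6-trichlorobenzoyl chloride, Et3N, toluene, rt; then 31, DMAP, toluene, rt
Reagents that add atoms: none
Why: Yamaguchi esterification acylates the single free, hindered secondary hydroxyl through the acyl-DMAP species, and α-methyl-β-silyloxy acids tolerate these conditions without C2 epimerisation.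

Step 19
Reactants: 33 seco-ester
Product: 35 3,19,23-tris-O-TBS macrolide (22-membered lactone; E-C14=C15), via alkylborane 34 (not isolated)
Conditions: 9-BBN-H (2.5 equiv), THF, rt; then slow addition to Pd(dppf)Cl2 (20 mol %), AsPh3 (40 mol %), Cs2CO3 (4 equiv), DMF/THF/H2O, 1 mM, 45 °C
Reagents that add atoms: none
Why: 9-BBN hydroborates only the terminal alkene, and the intramolecular B-alkyl Suzuki–Miyaura coupling with the E-vinyl iodide forms C15–C16 with retention and closes the ring, while acetates and silyl ethers tolerate the mild carbonate base.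

Step 20
Reactants: 35 tris-TBS macrolide
Product: 36 target CNP0381697.2
Conditions: HF·pyridine, pyridine, THF, 0 °C to rt (plastic vessel)
Reagents that add atoms: none
Why: Buffered fluoride desilylation frees the C3, C19 and C23 hydroxyls under weakly acidic conditions, where the acetates and the lactone neither migrate nor cleave.

**Compound list**
1 | pent-4-yn-1-ol | C#CCCCO | starting material
2 | (E)-alkenyl(dimethyl)alane, O-aluminated | C[Al](C)/C=C(\C)CCCO[Al](C)C | intermediate
3 | (E)-5-iodo-4-methylpent-4-en-1-ol | I/C=C(\C)CCCO | intermediate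
4 | (E)-5-iodo-4-methylpent-4-enal | I/C=C(\C)CCC=O | intermediate
5 | triethyl(vinyloxy)silane | C=CO[Si](CC)(CC)CC | starting material
6 | (3S,6E)-7-iodo-6-methyl-3-(triethylsilyloxy)hept-6-enal | I/C=C(\C)CC[C@H](O[Si](CC)(CC)CC)CC=O | intermediate
7 | 2-(triethylsilyloxy)buta-1,3-diene | C=CC(=C)O[Si](CC)(CC)CC | starting material
8 | (5S,7S,10E)-11-iodo-10-methyl-5,7-bis(triethylsilyloxy)undeca-1,10-dien-3-one | I/C=C(\C)CC[C@H](O[Si](CC)(CC)CC)C[C@H](O[Si](CC)(CC)CC)CC(=O)C=C | intermediate
9 | propanal | CCC=O | starting material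
10 | (2R,7S,9S,12E)-13-iodo-2,12-dimethyl-5-oxo-7,9-bis(triethylsilyloxy)tridec-12-enal | I/C=C(\C)CC[C@H](O[Si](CC)(CC)CC)C[C@H](O[Si](CC)(CC)CC)CC(=O)CC[C@@H](C)C=O | intermediate
11 | (2S,3S,4R,9S,11S,14E)-3-hydroxy-15-iodo-2,4,14-trimethyl-7-oxo-9,11-bis(triethylsilyloxy)pentadec-14-enal | I/C=C(\C)CC[C@H](O[Si](CC)(CC)CC)C[C@H](O[Si](CC)(CC)CC)CC(=O)CC[C@@H](C)[C@H](O)[C@H](C)C=O | intermediate
12 | 3-O-TBS ether of 11 | I/C=C(\C)CC[C@H](O[Si](CC)(CC)CC)C[C@H](O[Si](CC)(CC)CC)CC(=O)CC[C@@H](C)[C@H](O[Si](C)(C)C(C)(C)C)[C@H](C)C=O | intermediate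
13 | carboxylic acid from 12 | I/C=C(\C)CC[C@H](O[Si](CC)(CC)CC)C[C@H](O[Si](CC)(CC)CC)CC(=O)CC[C@@H](C)[C@H](O[Si](C)(C)C(C)(C)C)[C@H](C)C(=O)O | intermediate
14 | (2S,3S,4R,9S,11S,14E)-3-(TBSO)-9,11-dihydroxy-15-iodo-2,4,14-trimethyl-7-oxopentadec-14-enoic acid | I/C=C(\C)CC[C@H](O)C[C@H](O)CC(=O)CC[C@@H](C)[C@H](O[Si](C)(C)C(C)(C)C)[C@H](C)C(=O)O | intermediate
15 | (2S,3S,4R,7S,9R,11S,14E)-3-(TBSO)-7,9,11-trihydroxy-15-iodo-2,4,14-trimethylpentadec-14-enoic acid | I/C=C(\C)CC[C@H](O)C[C@H](O)C[C@@H](O)CC[C@@H](C)[C@H](O[Si](C)(C)C(C)(C)C)[C@H](C)C(=O)O | intermediate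
16 | acetic mixed anhydride of 17 | I/C=C(\C)CC[C@H](OC(C)=O)C[C@H](OC(C)=O)C[C@@H](OC(C)=O)CC[C@@H](C)[C@H](O[Si](C)(C)C(C)(C)C)[C@H](C)C(=O)OC(C)=O | intermediate
17 | (2S,3S,4R,7S,9R,11S,14E)-7,9,11-triacetoxy-3-(TBSO)-15-iodo-2,4,14-trimethylpentadec-14-enoic acid | I/C=C(\C)CC[C@H](OC(C)=O)C[C@H](OC(C)=O)C[C@@H](OC(C)=O)CC[C@@H](C)[C@H](O[Si](C)(C)C(C)(C)C)[C@H](C)C(=O)O | intermediate
18 | butanal | CCCC=O | starting material
19 | (E)-tert-butyldimethyl(3-methylbuta-1,3-dienyloxy)silane | C=C(C)/C=C/O[Si](C)(C)C(C)(C)C | starting material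
20 | (2E,5R)-5-hydroxy-3-methyloct-2-enal | CCC[C@H](C/C(C)=C/C=O)O | intermediate
21 | (4R,6E)-6-methyl-8-oxooct-6-en-4-yl acetate | CCC[C@H](C/C(C)=C/C=O)OC(C)=O | intermediate
22 | (Z)-tert-butyldimethyl(prop-1-enyloxy)silane | C/C=C\O[Si](C)(C)C(C)(C)C | starting material
23 | (4R,6E,8R,9R)-8-(TBSO)-6,9-dimethyl-10-oxodec-6-en-4-yl acetate | CCC[C@H](C/C(C)=C/[C@@H](O[Si](C)(C)C(C)(C)C)[C@@H](C)C=O)OC(C)=O | intermediate
24 | allylboronic acid pinacol ester | C=CCB1OC(C)(C)C(C)(C)O1 | starting material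
25 | O21-Bpin borate of 26 | CCC[C@H](C/C(C)=C/[C@@H](O[Si](C)(C)C(C)(C)C)[C@@H](C)[C@@H](OB1OC(C)(C)C(C)(C)O1)CC=C)OC(C)=O | intermediate
26 | (4R,6E,8R,9S,10S)-8-(TBSO)-10-hydroxy-6,9-dimethyltrideca-6,12-dien-4-yl acetate | CCC[C@H](C/C(C)=C/[C@@H](O[Si](C)(C)C(C)(C)C)[C@@H](C)[C@@H](O)CC=C)OC(C)=O | intermediate
27 | 12,13-diol of 26 (epimers at the new carbinol) | CCC[C@H](C/C(C)=C/[C@@H](O[Si](C)(C)C(C)(C)C)[C@@H](C)[C@@H](O)CC(O)CO)OC(C)=O | intermediate
28 | (4R,6E,8R,9S,10S)-8-(TBSO)-10-hydroxy-6,9-dimethyl-12-oxododec-6-en-4-yl acetate | CCC[C@H](C/C(C)=C/[C@@H](O[Si](C)(C)C(C)(C)C)[C@@H](C)[C@@H](O)CC=O)OC(C)=O | intermediate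
29 | O19-Bpin borate of 30 | CCC[C@H](C/C(C)=C/[C@@H](O[Si](C)(C)C(C)(C)C)[C@@H](C)[C@@H](O)C[C@H](OB1OC(C)(C)C(C)(C)O1)CC=C)OC(C)=O | intermediate
30 | (4R,6E,8R,9S,10S,12R)-8-(TBSO)-10,12-dihydroxy-6,9-dimethylpentadeca-6,14-dien-4-yl acetate | CCC[C@H](C/C(C)=C/[C@@H](O[Si](C)(C)C(C)(C)C)[C@@H](C)[C@@H](O)C[C@H](O)CC=C)OC(C)=O | intermediate
31 | (4R,6E,8R,9S,10S,12R)-8,12-bis(TBSO)-10-hydroxy-6,9-dimethylpentadeca-6,14-dien-4-yl acetate | CCC[C@H](C/C(C)=C/[C@@H](O[Si](C)(C)C(C)(C)C)[C@@H](C)[C@@H](O)C[C@H](O[Si](C)(C)C(C)(C)C)CC=C)OC(C)=O | intermediate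
32 | 2,4,6-trichlorobenzoic mixed anhydride of 17 | I/C=C(\C)CC[C@H](OC(C)=O)C[C@H](OC(C)=O)C[C@@H](OC(C)=O)CC[C@@H](C)[C@H](O[Si](C)(C)C(C)(C)C)[C@H](C)C(=O)OC(=O)c1c(Cl)cc(Cl)cc1Cl | intermediate
33 | seco-ester (17 acylating O21 of 31) | I/C=C(\C)CC[C@H](OC(C)=O)C[C@H](OC(C)=O)C[C@@H](OC(C)=O)CC[C@@H](C)[C@H](O[Si](C)(C)C(C)(C)C)[C@H](C)C(=O)O[C@H]([C@H](C)[C@H](O[Si](C)(C)C(C)(C)C)/C=C(\C)C[C@H](OC(C)=O)CCC)C[C@H](O[Si](C)(C)C(C)(C)C)CC=C | intermediate
34 | C16 B-alkyl-9-BBN derivative of 33 | I/C=C(\C)CC[C@H](OC(C)=O)C[C@H](OC(C)=O)C[C@@H](OC(C)=O)CC[C@@H](C)[C@H](O[Si](C)(C)C(C)(C)C)[C@H](C)C(=O)O[C@H]([C@H](C)[C@H](O[Si](C)(C)C(C)(C)C)/C=C(\C)C[C@H](OC(C)=O)CCC)C[C@H](O[Si](C)(C)C(C)(C)C)CCCB1C2CCCC1CCC2 | intermediate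
35 | 3,19,23-tris-O-TBS macrolide | CCC[C@H](C/C(C)=C/[C@@H](O[Si](C)(C)C(C)(C)C)[C@@H](C)[C@@H]1C[C@H](O[Si](C)(C)C(C)(C)C)CCC/C=C(\C)CC[C@H](OC(C)=O)C[C@H](OC(C)=O)C[C@@H](OC(C)=O)CC[C@@H](C)[C@H](O[Si](C)(C)C(C)(C)C)[C@H](C)C(=O)O1)OC(C)=O | intermediate
36 | CNP0381697.2 | CCC[C@H](C/C(C)=C/[C@@H](O)[C@@H](C)[C@@H]1C[C@H](O)CCC/C=C(\C)CC[C@H](OC(C)=O)C[C@H](OC(C)=O)C[C@@H](OC(C)=O)CC[C@@H](C)[C@H](O)[C@H](C)C(=O)O1)OC(C)=O | target

**Total step count:** 20. **Longest linear sequence:** 13 (steps 1–10, then 18–20). The C16–C30 branch runs 7 steps before the union.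

**Three steps most likely to fail**

1. Step 13 (the proposed new method). The risks are that the enal is too weakly electrophilic in the confined pocket, or that the anti or facial selectivity erodes. The fallback uses known chemistry, sets out from 21 and returns at 23. (S)-TRIP-catalysed allylboration of 21 with (E)-crotylboronic acid pinacol ester gives the anti bis-allylic alcohol F1. TBSOTf/2,6-lutidine converts it to the silyl ether F2. OsO4/NaIO4 cleavage of the monosubstituted alkene of F2 then delivers 23.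

2. Step 4. The risks are an insufficient catalyst override of the 1,3-anti bias, or competing hetero-Diels–Alder reaction of the siloxydiene. The fallback sets out from 6 and returns at 8. A cinchona alkaloid (O-TMS-quinine or O-TMS-quinidine, whichever gives 9,11-syn)/LiClO4-catalysed acetyl chloride–aldehyde cyclocondensation gives the β-lactone F3. MeONHMe·HCl/Me2AlCl opens it to the hydroxy Weinreb amide F4. TESOTf gives the bis-silyl amide F5. Vinylmagnesium bromide with an acidic quench then gives 8.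

3. Step 19. The risks are oligomerisation, protodeboronation or slow closure of the 22-membered ring. The fallback sets out from 17 and 31 (step 18 is skipped) and returns at 35. Compound 31 is hydroborated with 9-BBN and cross-coupled intermolecularly with iodide 17 under the same Pd conditions to give the seco acid F6. Its only free hydroxyl (C21) is then closed onto C1 by Yamaguchi macrolactonisation at high dilution to give 35.

**Further compounds**
F1 | step 13 | (4R,6E,8S,9S)-8-hydroxy-6,9-dimethylundeca-6,10-dien-4-yl acetate | CCC[C@H](C/C(C)=C/[C@@H](O)[C@@H](C)C=C)OC(C)=O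
F2 | step 13 | (4R,6E,8S,9S)-8-(tert-butyldimethylsilyloxy)-6,9-dimethylundeca-6,10-dien-4-yl acetate | CCC[C@H](C/C(C)=C/[C@@H](O[Si](C)(C)C(C)(C)C)[C@@H](C)C=C)OC(C)=O
F3 | step 4 | (4S)-4-[(2S,5E)-6-iodo-5-methyl-2-(triethylsilyloxy)hex-5-enyl]oxetan-2-one | I/C=C(\C)CC[C@H](O[Si](CC)(CC)CC)C[C@H]1CC(=O)O1
F4 | step 4 | (3S,5S,8E)-3-hydroxy-9-iodo-N-methoxy-N,8-dimethyl-5-(triethylsilyloxy)non-8-enamide | I/C=C(\C)CC[C@H](O[Si](CC)(CC)CC)C[C@H](O)CC(=O)N(C)OC
F5 | step 4 | (3S,5S,8E)-9-iodo-N-methoxy-N,8-dimethyl-3,5-bis(triethylsilyloxy)non-8-enamide | I/C=C(\C)CC[C@H](O[Si](CC)(CC)CC)C[C@H](O[Si](CC)(CC)CC)CC(=O)N(C)OC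
F6 | step 19 | C1–C30 seco acid (21-OH free; 3,19,23-tris-O-TBS; 7,9,11,27-tetraacetate) | CCC[C@H](C/C(C)=C/[C@@H](O[Si](C)(C)C(C)(C)C)[C@@H](C)[C@@H](O)C[C@H](O[Si](C)(C)C(C)(C)C)CCC/C=C(\C)CC[C@H](OC(C)=O)C[C@H](OC(C)=O)C[C@@H](OC(C)=O)CC[C@@H](C)[C@H](O[Si](C)(C)C(C)(C)C)[C@H](C)C(=O)O)OC(C)=O
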